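Late in a run I want to know how much target the enzyme can have delivered by the end, so I count its turnovers against the charge. Free enzyme takes up starting material to the starting complex, which takes up the fed second substrate to the ternary complex. The ternary complex releases target and returns free enzyme, and target caught as idle adduct still counts as target.

the same everywhere: starting material 0.091 M; second substrate 1.50 equiv (fed, over 8.0 h); free enzyme 0.089 mol%; time 20 h

|  | temperature |
|---|---|
| alpha | 40 °C |
| delta | 10 °C |

1. the flask with the highest amount of target, in percent of the starting material charged ("all alike" if they lie within 1.5 percentage points) (alpha / delta / all alike)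
2. final target, as a percentage of the starting material charged, in alpha
3. final target, as a percentage of the starting material charged, in delta

- percent here means starting material units held: one idle adduct counts as two
- what is said of target includes idle adduct
- at 40 °C the constants are as listed, elsewhere as the activation energies and enthalpies make them
- in an amount of target, one idle adduct counts as one target

    free enzyme → unfolded enzyme (k1 = 9.7 × 10⁻⁴ h⁻¹, Ea1 = 265 kJ mol⁻¹)
    starting material + free enzyme ⇌ starting complex (K2 = 42 M⁻¹, k2 = 1.9 × 10⁵ M⁻¹ h⁻¹, Ea2 = 55.0 kJ mol⁻¹, ΔH2 = −15.0 kJ mol⁻¹)
    second substrate + starting complex ⇌ ternary complex (K3 = 12 M⁻¹, k3 = 1.2 × 10⁵ M⁻¹ h⁻¹, Ea3 = 44.0 kJ mol⁻¹, ΔH3 = −54.0 kJ mol⁻¹)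
    ternary complex → free enzyme + target (k4 = 320 h⁻¹, Ea4 = 88.0 kJ mol⁻¹)
    starting material + target ⇌ idle adduct, settled at all times (K5 = 6.2 M⁻¹, ΔH5 = −23.0 kJ mol⁻¹)
    (constants at 40 °C)

Target forms at 320 h⁻¹ times the ternary complex at 40 °C, and the ternary complex cannot exceed the catalyst charged. The fraction of the charge made therefore stays below that constant times the loading times the time. In delta the constant is smaller by a factor of 36, so this product is 15.9%, and I call it the turnover ceiling: the release constant at the flask's temperature times the loading times the time. In alpha the same product is 570%, more than the whole charge, and the half-life of free enzyme against unfolding, 715 h, is longer than the 20 h of the run. So I expect alpha ahead and delta below its ceiling, and the reckoning goes no further for alpha.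

The forecast names alpha, with 98.7% in alpha and 14% in delta, where “the nearly saturated enzyme runs at a ceiling”. Its delta figure is lower than my 15.9%, which is a bound and not a yield.

The simulation gives alpha ahead, with 99.0% in alpha and 13.7% in delta.

In delta the target reaches 86.2% of the ceiling, while the ternary complex, the resting state there, holds 91.6% of the catalyst at 10.0 h and 91.0% at 20.0 h, with 79% of the starting material still unbound. In alpha the target reaches 17.4% of the same product, with 0.63% of the starting material left and 1.20% of the catalyst as ternary complex at 20.0 h.

The same flask as alpha run at 15 °C has a ceiling of 30.3%, below the whole charge. It gives 24.5%, which is 80.9% of that ceiling, with 85.7% of the catalyst as ternary complex at 20.0 h.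

The numbers of this flask belong to no real substance, and the outcome is calculated.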